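**Retrosynthetic overview**
1. The γ-lactone is bought in as phosphonate 1 and dehydrogenated (via selenide 2 and selenoxide 3) to butenolide 4; C2–C3 comes from an enamine Michael addition of (R)-citronellal 5 (→ 6).
2. C4–C5 and the (E)-C6=C7 alkene come from a vinylogous aldol reaction of 6 with prenal 7 as its silyl dienolate 8 (→ 9); C9 is added by methylenation (→ 10), then acetylation (→ 11) and hydroboration (via borane 12 → 13).
3. Nine-membered ring: oxidation to aldehyde 14 and intramolecular Horner–Wadsworth–Emmons olefination at C1=C9 (→ xenicane lactone 15).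
4. Cyclopropane and eight-membered ring: photochemical transannular C7–C9 bonding with C2→C6 hydrogen shift contracts the nine-membered ring (→ 16); singlet-oxygen ene reaction of the side chain in the same flask gives 17.
5. Ring order: γ-lactone → nine-membered carbocycle → cyclopropane plus eight-membered ring.

Assumption: phosphonate 1 is a catalogue compound (otherwise one Arbuzov step from 2-bromo-γ-butyrolactone and triethyl phosphite).
Assumption on locants: xenicane/crenulatane numbers are used throughout: C1 lactone α-carbon, C19 lactone C=O, C2 lactone β-carbon, C18 OCH2, C3 (side-chain bearing), C4 (O-bearing), C5, C6 (methyl C20), C7, C8, C9, side chain C10–C17.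

**Step 1**
Reactants: 1 diethyl (2-oxooxolan-3-yl)phosphonate
Product: 4 diethyl (2-oxo-2,5-dihydrofuran-3-yl)phosphonate, via selenide 2 (not isolated), via selenoxide 3 (not isolated)
Conditions: NaH, THF, 0 °C; PhSeBr, 0 °C; then 30% H2O2 (3 equiv), CH2Cl2/H2O, 0 °C to rt
Reagents that add atoms: none
Why: α-Selenenylation of the phosphonate-stabilised lactone enolate followed by selenoxide syn-elimination can only run toward the ring CH2 and gives the doubly activated butenolide; no stereocentre is formed.

**Step 2**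
Reactants: 4 diethyl (2-oxo-2,5-dihydrofuran-3-yl)phosphonate; 5 (R)-citronellal
Product: 6 diethyl {(3S,4R)-4-[(2S,3R)-3,7-dimethyl-1-oxooct-6-en-2-yl]-2-oxooxolan-3-yl}phosphonate
Conditions: (R)-2-[diphenyl(trimethylsilyloxy)methyl]pyrrolidine (20 mol %), PhCO2H (20 mol %), toluene, 0 °C to rt
Reagents that add atoms: none
Why: Enamine-catalysed asymmetric Michael addition in which the (R)-diarylprolinol silyl ether shields one face of the (E)-enamine of 5 so that C3 is formed 3S, the acyclic synclinal transition state places C18 syn to C10 (H2/H3 trans), the epimerisable C1 settles trans to the new substituent, and C10 is carried over unchanged from 5.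

**Step 3**
Reactants: 7 3-methylbut-2-enal (prenal)
Product: 8 tert-butyl(dimethyl){[(1E)-3-methylbuta-1,3-dien-1-yl]oxy}silane
Conditions: tBuMe2SiOTf, Et3N, Et2O, 0 °C to rt
Reagents that add atoms: tert-butyldimethylsilyl trifluoromethanesulfonate, CC(C)(C)[Si](C)(C)OS(=O)(=O)C(F)(F)F
Why: Soft enolisation (γ-deprotonation and O-silylation) of the enal gives the silyl dienol ether that serves as the vinylogous nucleophile; no stereocentre.

**Step 4**
Reactants: 6 Michael adduct aldehyde; 8 silyl dienol ether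
Product: 9 diethyl {(3S,4R)-4-[(2E,5R,6S,7R)-5-hydroxy-3,7,11-trimethyl-1-oxododeca-2,10-dien-6-yl]-2-oxooxolan-3-yl}phosphonate
Conditions: (4S)-4-(1H-indol-3-ylmethyl)-3-(4-methylbenzenesulfonyl)-2-phenyl-1,3,2-oxazaborolidin-5-one (1.5 equiv), iPrOH (1.5 equiv), EtCN, −78 °C
Reagents that add atoms: none
Why: Vinylogous Mukaiyama aldol reaction in which the dienolate attacks through its terminal CH2 so that the C4–C5 bond and the (E)-C6=C7 enal form together (s-trans dienolate), while the tryptophan-derived boron Lewis acid exposes the Re face of the aldehyde and sets 4R under reagent control over the weak Felkin bias of the doubly branched C3.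

**Step 5**
Reactants: 9 hydroxy enal
Product: 10 diethyl {(3S,4R)-4-[(3E,6R,7S,8R)-6-hydroxy-4,8,12-trimethyltrideca-1,3,11-trien-7-yl]-2-oxooxolan-3-yl}phosphonate
Conditions: RhCl(PPh3)3 (2.5 mol %), Me3SiCHN2, PPh3, iPrOH, THF, rt
Reagents that add atoms: (trimethylsilyl)diazomethane, C[Si](C)(C)C=[N+]=[N-]
Why: Rhodium-catalysed methylenation (a salt-free Wittig olefination with the ylide generated in the flask) turns the enal into the terminal 1,3-diene and brings in C9 under neutral conditions that spare the acidic phosphonolactone and the δ-hydroxy enal; no stereocentre is touched.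

**Step 6**
Reactants: 10 dienol
Product: 11 (3E,6R,7S,8R)-7-[(3R,4S)-4-(diethoxyphosphoryl)-5-oxooxolan-3-yl]-4,8,12-trimethyltrideca-1,3,11-trien-6-yl acetate
Conditions: Ac2O, pyridine, 4-(dimethylamino)pyridine (10 mol %), CH2Cl2, 0 °C to rt
Reagents that add atoms: acetic anhydride, CC(=O)OC(C)=O
Why: Nucleophile-catalysed acylation of the hindered secondary alcohol installs the C4 acetate with retention of configuration.

**Step 7**
Reactants: 11 diene acetate
Product: 13 (3E,6R,7S,8R)-7-[(3R,4S)-4-(diethoxyphosphoryl)-5-oxooxolan-3-yl]-1-hydroxy-4,8,12-trimethyltrideca-3,11-dien-6-yl acetate, via alkylborane 12 (not isolated)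
Conditions: 9-borabicyclo[3.3.1]nonane, THF, 0 °C to rt; then aq. NaOAc, 30% H2O2, 0 °C
Reagents that add atoms: hydrogen peroxide, OO
Why: Hydroboration–oxidation in which the bulky dialkylborane adds anti-Markovnikov only to the monosubstituted terminus of the diene (both trisubstituted alkenes are far slower) and buffered peroxide gives the C9 primary alcohol without touching acetate, lactone or phosphonate.

**Step 8**
Reactants: 13 hydroxy phosphonate
Product: 15 xenicane lactone (3aS,4S,5R,7E,10E)-7-methyl-4-[(2R)-6-methylhept-5-en-2-yl]-1-oxo-3,3a,4,5,6,9-hexahydro-1H-cyclonona[c]furan-5-yl acetate, via aldehyde 14 (not isolated)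
Conditions: Dess–Martin periodinane, pyridine, CH2Cl2, 0 °C; filter, concentrate; then LiCl, iPr2NEt, MeCN (1 mM, syringe pump), rt
Reagents that add atoms: none
Why: Dess–Martin oxidation gives the β,γ-unsaturated aldehyde, which is closed at once at high dilution by an intramolecular Horner–Wadsworth–Emmons olefination under Masamune–Roush conditions; the nine-membered ring admits only the ring-cis C1=C9 alkene (1(9)E) beside the preset 6E alkene, and C2, C3, C4 and C10 are untouched.

**Step 9**
Reactants: 15 xenicane lactone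
Product: 17 target hydroperoxide (acetoxycrenulide carrying the (2R,4E)-6-hydroperoxy-6-methylhept-4-en-2-yl side chain), via acetoxycrenulide 16 (not isolated)
Conditions: xanthone (9H-xanthen-9-one, 20 mol %), hν (365 nm), degassed MeCN, rt; then methylene blue (3,7-bis(dimethylamino)phenothiazin-5-ium chloride, 1 mol %), O2, hν (red LED, 630 nm), 0 °C
Reagents that add atoms: dioxygen, O=O
Why: Proposed new method: triplet energy transfer reaches only the alkylidene lactone (the isolated alkenes lie above the sensitiser), C9 bonds to C7 across the ring, and the 1,4-diradical is quenched by transannular 1,5-hydrogen transfer from C2 to C6 (an interrupted di-π-methane or photochemical homo-ene process, whose closest known relatives are the direct-irradiation isomerisation of 4-hydroxy xenicane lactones to crenulatanes and the thermal homodienyl 1,5-hydrogen shift run in reverse), so that the cis-fused cyclopropane (7S,9S), the 6R methyl centre and the butenolide alkene are set in one event by the C2–C4 stereocentres of the (E)-cyclononene, after which dye-sensitised singlet oxygen attacks the only electron-rich alkene left in a Schenck ene reaction that removes the C11 hydrogen and gives the (12E) tertiary hydroperoxide, separated by chromatography from its secondary regioisomer.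

**Compound list**
1 | diethyl (2-oxooxolan-3-yl)phosphonate (racemic) | CCOP(=O)(OCC)C1CCOC1=O | starting material
2 | diethyl [2-oxo-3-(phenylselanyl)oxolan-3-yl]phosphonate (racemic) | CCOP(=O)(OCC)C1([Se]c2ccccc2)CCOC1=O | intermediate (not isolated)
3 | diethyl [2-oxo-3-(phenylseleninyl)oxolan-3-yl]phosphonate (selenoxide, racemic) | CCOP(=O)(OCC)C1([Se](=O)c2ccccc2)CCOC1=O | intermediate (not isolated)
4 | diethyl (2-oxo-2,5-dihydrofuran-3-yl)phosphonate | CCOP(=O)(OCC)C1=CCOC1=O | intermediate
5 | (R)-citronellal, (3R)-3,7-dimethyloct-6-enal | O=CC[C@H](C)CCC=C(C)C | starting material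
6 | diethyl {(3S,4R)-4-[(2S,3R)-3,7-dimethyl-1-oxooct-6-en-2-yl]-2-oxooxolan-3-yl}phosphonate | CCOP(=O)(OCC)[C@@H]1C(=O)OC[C@H]1[C@@H](C=O)[C@H](C)CCC=C(C)C | intermediate
7 | 3-methylbut-2-enal (prenal) | CC(C)=CC=O | starting material
8 | tert-butyl(dimethyl){[(1E)-3-methylbuta-1,3-dien-1-yl]oxy}silane | C=C(C)/C=C/O[Si](C)(C)C(C)(C)C | intermediate
9 | diethyl {(3S,4R)-4-[(2E,5R,6S,7R)-5-hydroxy-3,7,11-trimethyl-1-oxododeca-2,10-dien-6-yl]-2-oxooxolan-3-yl}phosphonate | CCOP(=O)(OCC)[C@@H]1C(=O)OC[C@H]1[C@@H]([C@H](O)C/C(C)=C/C=O)[C@H](C)CCC=C(C)C | intermediate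
10 | diethyl {(3S,4R)-4-[(3E,6R,7S,8R)-6-hydroxy-4,8,12-trimethyltrideca-1,3,11-trien-7-yl]-2-oxooxolan-3-yl}phosphonate | CCOP(=O)(OCC)[C@@H]1C(=O)OC[C@H]1[C@@H]([C@H](O)C/C(C)=C/C=C)[C@H](C)CCC=C(C)C | intermediate
11 | (3E,6R,7S,8R)-7-[(3R,4S)-4-(diethoxyphosphoryl)-5-oxooxolan-3-yl]-4,8,12-trimethyltrideca-1,3,11-trien-6-yl acetate | CCOP(=O)(OCC)[C@@H]1C(=O)OC[C@H]1[C@@H]([C@H](OC(C)=O)C/C(C)=C/C=C)[C@H](C)CCC=C(C)C | intermediate
12 | (3E,6R,7S,8R)-1-(9-borabicyclo[3.3.1]nonan-9-yl)-7-[(3R,4S)-4-(diethoxyphosphoryl)-5-oxooxolan-3-yl]-4,8,12-trimethyltrideca-3,11-dien-6-yl acetate | CCOP(=O)(OCC)[C@@H]1C(=O)OC[C@H]1[C@@H]([C@H](OC(C)=O)C/C(C)=C/CCB1C2CCCC1CCC2)[C@H](C)CCC=C(C)C | intermediate (not isolated)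
13 | (3E,6R,7S,8R)-7-[(3R,4S)-4-(diethoxyphosphoryl)-5-oxooxolan-3-yl]-1-hydroxy-4,8,12-trimethyltrideca-3,11-dien-6-yl acetate | CCOP(=O)(OCC)[C@@H]1C(=O)OC[C@H]1[C@@H]([C@H](OC(C)=O)C/C(C)=C/CCO)[C@H](C)CCC=C(C)C | intermediate
14 | (3E,6R,7S,8R)-7-[(3R,4S)-4-(diethoxyphosphoryl)-5-oxooxolan-3-yl]-4,8,12-trimethyl-1-oxotrideca-3,11-dien-6-yl acetate | CCOP(=O)(OCC)[C@@H]1C(=O)OC[C@H]1[C@@H]([C@H](OC(C)=O)C/C(C)=C/CC=O)[C@H](C)CCC=C(C)C | intermediate (not isolated)
15 | xenicane lactone (4-O-acetyl-4-hydroxydictyolactone type; 1(9)E,2S,3S,4R,6E,10R): (3aS,4S,5R,7E,10E)-7-methyl-4-[(2R)-6-methylhept-5-en-2-yl]-1-oxo-3,3a,4,5,6,9-hexahydro-1H-cyclonona[c]furan-5-yl acetate | CC(=O)O[C@@H]1C/C(C)=C/C/C=C2/C(=O)OC[C@H]2[C@@H]1[C@H](C)CCC=C(C)C | intermediate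
16 | acetoxycrenulide (3S,4R,6R,7S,9S,10R): eight-membered ring C1–C7/C9 fused to the butenolide (C1=C2, C19=O on C1, C18H2–O on C2) and to the cis-cyclopropane C7–C8–C9; 4-OAc, 6-Me, (2R)-6-methylhept-5-en-2-yl at C3 | CC(=O)O[C@@H]1C[C@@H](C)[C@@H]2C[C@@H]2C2=C(COC2=O)[C@@H]1[C@H](C)CCC=C(C)C | intermediate (not isolated)
17 | CNP0205234.1: acetoxycrenulide (3S,4R,6R,7S,9S,10R) with the (2R,4E)-6-hydroperoxy-6-methylhept-4-en-2-yl side chain | CC(=O)O[C@@H]1C[C@@H](C)[C@@H]2C[C@@H]2C2=C(COC2=O)[C@@H]1[C@H](C)C/C=C/C(C)(C)OO | target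

**Step count**
Total: 9 steps. Longest linear sequence: 8 steps (1, 2, 4, 5, 6, 7, 8, 9); step 3 makes reagent 8.

**Steps most likely to fail and their fallbacks**

Step 2 (enamine Michael addition to an unusual cyclic phosphonate acceptor; the C2/C3 diastereoselectivity is an extrapolation). The fallback sets out from 5 and comes back at 6. Citronellal 5 is converted with Me3SiCl, Et3N and NaI in MeCN into its (Z)-trimethylsilyl enol ether F1. F1 is then added to 4 in a Mukaiyama–Michael reaction catalysed by Cu(OTf)2 with 2,2′-(propane-2,2-diyl)bis[(4S)-4-tert-butyl-4,5-dihydro-1,3-oxazole] (or its enantiomer, whichever matches C10) in CH2Cl2 at −78 °C, where the phosphoryl and lactone carbonyl oxygens of 4 chelate the copper. The resulting silyl ketene acetal F2 is hydrolysed on aqueous work-up to 6.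

Step 8 (closing a strained nine-membered ring that already holds an E alkene by olefination, with a β,γ-unsaturated aldehyde that can slip into conjugation). The fallback sets out from aldehyde 14 (used crude) and comes back at 15, closing the same C1=C9 bond by alkene metathesis instead. Aldehyde 14 is methylenated (RhCl(PPh3)3, Me3SiCHN2, PPh3, iPrOH) to the terminal alkene phosphonate F3. The phosphonate is then spent in an intermolecular Horner–Wadsworth–Emmons reaction with aqueous formaldehyde (K2CO3, 0 °C) to give the α-methylene lactone F4. Ring-closing metathesis of F4 (second-generation Hoveyda–Grubbs catalyst, toluene, 80 °C, 1 mM) between the methylene lactone and the terminal vinyl group expels ethene and gives 15, the ring again allowing only the ring-cis C1=C9 alkene.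

Step 9 (the sensitised one-flask ring contraction and oxygenation is unprecedented on this acetate; over-irradiation of the vinylcyclopropane product and about 1:1 ene regiochemistry are the main hazards). The fallback sets out from 15 and comes back at 16, which is then isolated. The acetate of 15 is removed (K2CO3, MeOH, 0 °C) to give the free alcohol F5, the substrate type for which the photoisomerisation has direct precedent. Direct irradiation of F5 (254 nm, degassed benzene) gives hydroxycrenulide F6, and Ac2O/pyridine/4-(dimethylamino)pyridine returns 16. Isolated 16 is then photo-oxygenated in a separate operation (O2, methylene blue, red light, 0 °C) to 17.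

**Further compounds**
F1 | step 2 | trimethyl{[(1Z,3R)-3,7-dimethylocta-1,6-dien-1-yl]oxy}silane | C[Si](C)(C)O/C=C\[C@H](C)CCC=C(C)C
F2 | step 2 | diethyl {(4R)-4-[(2S,3R)-3,7-dimethyl-1-oxooct-6-en-2-yl]-2-[(trimethylsilyl)oxy]-4,5-dihydrofuran-3-yl}phosphonate | CCOP(=O)(OCC)C1=C(O[Si](C)(C)C)OC[C@H]1[C@@H](C=O)[C@H](C)CCC=C(C)C
F3 | step 8 | (4E,7R,8S,9R)-8-[(3R,4S)-4-(diethoxyphosphoryl)-5-oxooxolan-3-yl]-5,9,13-trimethyltetradeca-1,4,12-trien-7-yl acetate | CCOP(=O)(OCC)[C@@H]1C(=O)OC[C@H]1[C@@H]([C@H](OC(C)=O)C/C(C)=C/CC=C)[C@H](C)CCC=C(C)C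
F4 | step 8 | (4E,7R,8S,9R)-5,9,13-trimethyl-8-[(3S)-4-methylidene-5-oxooxolan-3-yl]tetradeca-1,4,12-trien-7-yl acetate | C=C1C(=O)OC[C@H]1[C@@H]([C@H](OC(C)=O)C/C(C)=C/CC=C)[C@H](C)CCC=C(C)C
F5 | step 9 | deacetyl-15, 4-hydroxy xenicane lactone (1(9)E,2S,3S,4R,6E,10R) | O[C@@H]1C/C(C)=C/C/C=C2/C(=O)OC[C@H]2[C@@H]1[C@H](C)CCC=C(C)C
F6 | step 9 | deacetyl-16, 4-hydroxycrenulide (3S,4R,6R,7S,9S,10R) | O[C@@H]1C[C@@H](C)[C@@H]2C[C@@H]2C2=C(COC2=O)[C@@H]1[C@H](C)CCC=C(C)C
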